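**Plan**

- Retrosynthesis: cut the acrylic acid C=C bond (back to a C5 aldehyde), then O1–C7a of the dihydrofuran, then C2–C3 (auxiliary aldol), then C3a–C3 (Pd enolate arylation) and finally the C7–O bond (lithiation–borylation–oxidation of a bromofluoroarene).
- Enabling feature: in the benzofuran core (O1, C2, C3, C3a, C4–C7, C7a) the carbon C7a lies para to C5, so a C5 formyl group activates a C7a–F bond for displacement by the C2 oxygen.
- Forward order: 3-bromo-4-fluorobenzaldehyde is converted into the arylacetic acid (C7–O first, then C3a–C3); the aldol with veratraldehyde joins C2–C3; reduction gives C9; the only ring closure is O1–C7a; side chain and deprotection follow.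
- Stereochemistry: the boron syn aldol on (R)-4-benzyl-2-oxazolidinone sets both centres as the (2R,3R) adduct. They become C2 (R) and C3 (S), are retained in the ring closure, and the syn relationship gives the 2,3-trans ring. The E alkene comes from the decarboxylative condensation.

Key step: step 11

Remark on numbering: the benzofuran numbering of the target (O1, C2, C3, C3a, C4–C7, C7a; C9 = hydroxymethyl carbon) is used for the corresponding atoms of all intermediates; Tr = triphenylmethyl, MOM = methoxymethyl.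

**Route**

Step 1
Reactants: 1 3-bromo-4-fluorobenzaldehyde
Product: 2 2-(3-bromo-4-fluorophenyl)-1,3-dioxolane
Conditions: ethylene glycol, p-TsOH·H2O (cat.), toluene, reflux, Dean–Stark
Reagents that add atoms: ethylene glycol, OCCO
Why: Acid-catalysed acetalisation with azeotropic removal of water should mask the formyl group as a 1,3-dioxolane that is inert to the lithium amide, organozinc, boron enolate and hydride reagents used later.

Step 2
Reactants: 2 2-(3-bromo-4-fluorophenyl)-1,3-dioxolane
Product: 5 3-bromo-5-(1,3-dioxolan-2-yl)-2-fluorophenol, via aryllithium 3 (not isolated), via lithium aryltrimethoxyborate 4 (not isolated)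
Conditions: LDA, THF, −78 °C; B(OMe)3, −78 → 0 °C; aq NaOH, 30% H2O2, 0 °C → rt; NH4Cl work-up
Reagents that add atoms: hydrogen peroxide, OO
Why: Directed ortho-metalation: fluorine acidifies its only remaining ortho C–H (the future C7), LDA at −78 °C should remove it without bromine–lithium exchange, and borylation followed by alkaline peroxide oxidation (aryl shift from boron to oxygen) should give the phenol while the acetal stays intact in base.

Step 3
Reactants: 5 3-bromo-5-(1,3-dioxolan-2-yl)-2-fluorophenol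
Product: 6 2-[3-bromo-4-fluoro-5-(methoxymethoxy)phenyl]-1,3-dioxolane
Conditions: MOMCl, i-Pr2NEt, CH2Cl2, 0 °C → rt
Reagents that add atoms: chloromethyl methyl ether, COCCl
Why: O-Alkylation of the phenol with MOMCl under amine base (Williamson-type etherification) should give an acetal ether that withstands every basic, organometallic and reducing step up to the final acid treatment.

Step 4
Reactants: 6 2-[3-bromo-4-fluoro-5-(methoxymethoxy)phenyl]-1,3-dioxolane; 7 ethyl bromoacetate
Product: 9 ethyl 2-[5-(1,3-dioxolan-2-yl)-2-fluoro-3-(methoxymethoxy)phenyl]acetate, via Reformatsky reagent 8 (not isolated)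
Conditions: 7, Zn dust, TMSCl (cat.), THF, 40 °C; then 6, Pd(dba)2 (2 mol%), Q-Phos (2 mol%), THF, rt → 60 °C
Reagents that add atoms: none
Why: Palladium-catalysed cross-coupling of a Reformatsky zinc enolate with an aryl bromide (Negishi-type α-arylation of an ester) should forge C3a–C3; the weakly basic zinc enolate leaves the acetal, the MOM ether and the C–F bond alone.

Step 5
Reactants: 9 ethyl 2-[5-(1,3-dioxolan-2-yl)-2-fluoro-3-(methoxymethoxy)phenyl]acetate
Product: 10 2-[5-(1,3-dioxolan-2-yl)-2-fluoro-3-(methoxymethoxy)phenyl]acetic acid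
Conditions: LiOH·H2O, THF/H2O 3:1, 0 °C → rt; 10% aq citric acid to pH 4, 0 °C
Reagents that add atoms: lithium hydroxide, [Li+].[OH-]
Why: Saponification of the ethyl ester; acidification only to pH 4 with cold citric acid should free the arylacetic acid without hydrolysing the dioxolane or the MOM ether.

Step 6
Reactants: 10 2-[5-(1,3-dioxolan-2-yl)-2-fluoro-3-(methoxymethoxy)phenyl]acetic acid; 11 (R)-4-benzyl-1,3-oxazolidin-2-one
Product: 13 (4R)-4-benzyl-3-{2-[5-(1,3-dioxolan-2-yl)-2-fluoro-3-(methoxymethoxy)phenyl]acetyl}-1,3-oxazolidin-2-one, via mixed pivalic anhydride 12 (not isolated)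
Conditions: PivCl, Et3N, THF, −20 °C; then LiCl, 11, −20 °C → rt
Reagents that add atoms: none
Why: N-Acylation of the oxazolidinone through the mixed pivalic anhydride (LiCl/Et3N protocol) should attach the chiral auxiliary, attack occurring at the less hindered arylacetyl carbonyl.

Step 7
Reactants: 13 (4R)-4-benzyl-3-{2-[5-(1,3-dioxolan-2-yl)-2-fluoro-3-(methoxymethoxy)phenyl]acetyl}-1,3-oxazolidin-2-one; 14 veratraldehyde (3,4-dimethoxybenzaldehyde)
Product: 17 (4R)-4-benzyl-3-[(2R,3R)-3-(3,4-dimethoxyphenyl)-2-[5-(1,3-dioxolan-2-yl)-2-fluoro-3-(methoxymethoxy)phenyl]-3-hydroxypropanoyl]-1,3-oxazolidin-2-one, via Z-dibutylboron enolate 15 (not isolated), via dibutylboron aldolate 16 (not isolated)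
Conditions: Bu2BOTf, i-Pr2NEt, CH2Cl2, −78 → 0 °C; 14, −78 → 0 °C; pH 7 buffer, MeOH, 30% H2O2, 0 °C
Reagents that add atoms: none
Why: Evans boron aldol reaction: soft enolisation should give the Z-dibutylboron enolate, which adds to veratraldehyde through a chair Zimmerman–Traxler transition state on the enolate face away from the benzyl group of the dipole-opposed (R)-auxiliary, setting both stereocentres as the (2R,3R) syn adduct (the future C3 and C2).

Step 8
Reactants: 17 (4R)-4-benzyl-3-[(2R,3R)-3-(3,4-dimethoxyphenyl)-2-[5-(1,3-dioxolan-2-yl)-2-fluoro-3-(methoxymethoxy)phenyl]-3-hydroxypropanoyl]-1,3-oxazolidin-2-one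
Product: 18 (1R,2S)-1-(3,4-dimethoxyphenyl)-2-[5-(1,3-dioxolan-2-yl)-2-fluoro-3-(methoxymethoxy)phenyl]propane-1,3-diol
Conditions: LiBH4, MeOH (2 equiv), THF, 0 °C; aq NH4Cl work-up (auxiliary 11 recovered)
Reagents that add atoms: none
Why: Reductive cleavage of the N-acyl oxazolidinone with lithium borohydride should reduce only the exocyclic imide carbonyl to the primary alcohol (C9) and release the auxiliary; the stereocentres are no longer epimerisable once the carbonyl is gone, and the acetal, MOM ether and aryl fluoride are inert to borohydride.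

Step 9
Reactants: 18 (1R,2S)-1-(3,4-dimethoxyphenyl)-2-[5-(1,3-dioxolan-2-yl)-2-fluoro-3-(methoxymethoxy)phenyl]propane-1,3-diol
Product: 19 3-[(1R,2S)-1-(3,4-dimethoxyphenyl)-1,3-dihydroxypropan-2-yl]-4-fluoro-5-(methoxymethoxy)benzaldehyde
Conditions: PPTS (0.2 equiv), acetone/H2O 10:1, 45 °C
Reagents that add atoms: water, O
Why: Mild acid-catalysed acetal hydrolysis (transacetalisation to acetone) should release the C5 aldehyde; pyridinium tosylate is too weak an acid to cleave the phenolic MOM ether or to ionise the veratryl carbinol, so the C2 configuration is kept.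

Step 10
Reactants: 19 3-[(1R,2S)-1-(3,4-dimethoxyphenyl)-1,3-dihydroxypropan-2-yl]-4-fluoro-5-(methoxymethoxy)benzaldehyde
Product: 20 3-[(1R,2S)-1-(3,4-dimethoxyphenyl)-1-hydroxy-3-(triphenylmethoxy)propan-2-yl]-4-fluoro-5-(methoxymethoxy)benzaldehyde
Conditions: TrCl, Et3N, DMAP (cat.), CH2Cl2, rt
Reagents that add atoms: trityl chloride (chlorotriphenylmethane), ClC(c1ccccc1)(c1ccccc1)c1ccccc1
Why: Tritylation (SN1-type etherification via the trityl cation) is selective for the primary C9 hydroxyl on steric grounds, and the resulting ether cannot migrate to the neighbouring oxygen under base, leaving the C2 hydroxyl as the only nucleophile for the ring closure.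

Step 11
Reactants: 20 3-[(1R,2S)-1-(3,4-dimethoxyphenyl)-1-hydroxy-3-(triphenylmethoxy)propan-2-yl]-4-fluoro-5-(methoxymethoxy)benzaldehyde
Product: 22 (2R,3S)-2-(3,4-dimethoxyphenyl)-7-(methoxymethoxy)-3-[(triphenylmethoxy)methyl]-2,3-dihydro-1-benzofuran-5-carbaldehyde, via sodium alkoxide 21 (not isolated)
Conditions: NaH (1.3 equiv), THF (0.02 M), 0 °C → rt
Reagents that add atoms: none
Why: NaH deprotonates the C2 hydroxyl irreversibly; the alkoxide adds to the fluorine-bearing C7a to give a Meisenheimer anion whose charge is delocalised onto the para formyl oxygen, and loss of fluoride rearomatises the ring and forms O1–C7a (addition–elimination). The closest known reaction type is the intramolecular SNAr etherification of 2-(2-fluoroaryl)ethanols carrying a para or ortho carbonyl, cyano or nitro group, which gives 2,3-dihydrobenzofurans. The dihydrofuran closes in a 5-exo-trig mode: the attacked arene carbon lies in the new ring and the breaking C–F bond outside it. No stereocentre is created; C2 and C3 come from the aldol and are retained because neither the C2–O nor the C3–H bond is broken, so the syn aldol relationship should translate into the 2,3-trans ring with (2R,3S) configuration. The step needs O-arylation by the C2 oxygen alone: the C9 oxygen is locked as a trityl ether that cannot migrate, addition of the alkoxide to the formyl carbon is reversible whereas fluoride loss is not, and high dilution favours the five-membered closure over intermolecular reactions.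

Step 12
Reactants: 22 (2R,3S)-2-(3,4-dimethoxyphenyl)-7-(methoxymethoxy)-3-[(triphenylmethoxy)methyl]-2,3-dihydro-1-benzofuran-5-carbaldehyde; 23 malonic acid
Product: 25 (2E)-3-{(2R,3S)-2-(3,4-dimethoxyphenyl)-7-(methoxymethoxy)-3-[(triphenylmethoxy)methyl]-2,3-dihydro-1-benzofuran-5-yl}prop-2-enoic acid, via arylidenemalonic acid 24 (not isolated)
Conditions: 23 (3 equiv), pyridine, piperidine (cat.), 90 °C; cold citric acid work-up
Reagents that add atoms: none
Why: Doebner modification of the Knoevenagel condensation: the aldehyde condenses with malonic acid under piperidine catalysis and the arylidenemalonic acid decarboxylates in hot pyridine to the thermodynamically favoured E-acrylic acid; trityl and MOM ethers are stable in this basic medium.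

Step 13
Reactants: 25 (2E)-3-{(2R,3S)-2-(3,4-dimethoxyphenyl)-7-(methoxymethoxy)-3-[(triphenylmethoxy)methyl]-2,3-dihydro-1-benzofuran-5-yl}prop-2-enoic acid
Product: 26 (2E)-3-[(2R,3S)-2-(3,4-dimethoxyphenyl)-7-hydroxy-3-(hydroxymethyl)-2,3-dihydro-1-benzofuran-5-yl]prop-2-enoic acid (CNP0193199.1)
Conditions: 3 M aq HCl/THF 1:2, 45 °C
Reagents that add atoms: none
Why: Aqueous acid hydrolysis should remove the trityl ether (via the trityl cation) and the phenolic methoxymethyl acetal (via the methoxymethyl oxocarbenium ion), both far more acid-labile than the cyclic benzylic aryl ether, so C2 and C3 are untouched and the target is obtained.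

**Compound list**

1 | 3-bromo-4-fluorobenzaldehyde | O=Cc1ccc(F)c(Br)c1 | starting material
2 | 2-(3-bromo-4-fluorophenyl)-1,3-dioxolane | Fc1ccc(C2OCCO2)cc1Br | intermediate
3 | [3-bromo-5-(1,3-dioxolan-2-yl)-2-fluorophenyl]lithium | [Li]c1cc(C2OCCO2)cc(Br)c1F | intermediate (not isolated)
4 | lithium [3-bromo-5-(1,3-dioxolan-2-yl)-2-fluorophenyl]trimethoxyborate | [Li+].CO[B-](OC)(OC)c1cc(C2OCCO2)cc(Br)c1F | intermediate (not isolated)
5 | 3-bromo-5-(1,3-dioxolan-2-yl)-2-fluorophenol | Oc1cc(C2OCCO2)cc(Br)c1F | intermediate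
6 | 2-[3-bromo-4-fluoro-5-(methoxymethoxy)phenyl]-1,3-dioxolane | COCOc1cc(C2OCCO2)cc(Br)c1F | intermediate
7 | ethyl bromoacetate | CCOC(=O)CBr | starting material
8 | bromo(2-ethoxy-2-oxoethyl)zinc (Reformatsky reagent) | CCOC(=O)C[Zn]Br | intermediate (not isolated)
9 | ethyl 2-[5-(1,3-dioxolan-2-yl)-2-fluoro-3-(methoxymethoxy)phenyl]acetate | CCOC(=O)Cc1cc(C2OCCO2)cc(OCOC)c1F | intermediate
10 | 2-[5-(1,3-dioxolan-2-yl)-2-fluoro-3-(methoxymethoxy)phenyl]acetic acid | OC(=O)Cc1cc(C2OCCO2)cc(OCOC)c1F | intermediate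
11 | (R)-4-benzyl-1,3-oxazolidin-2-one | O=C1N[C@H](Cc2ccccc2)CO1 | starting material
12 | 2-[5-(1,3-dioxolan-2-yl)-2-fluoro-3-(methoxymethoxy)phenyl]acetic pivalic anhydride | CC(C)(C)C(=O)OC(=O)Cc1cc(C2OCCO2)cc(OCOC)c1F | intermediate (not isolated)
13 | (4R)-4-benzyl-3-{2-[5-(1,3-dioxolan-2-yl)-2-fluoro-3-(methoxymethoxy)phenyl]acetyl}-1,3-oxazolidin-2-one | O=C(Cc1cc(C2OCCO2)cc(OCOC)c1F)N1[C@H](Cc2ccccc2)COC1=O | intermediate
14 | veratraldehyde (3,4-dimethoxybenzaldehyde) | COc1ccc(C=O)cc1OC | starting material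
15 | (Z)-dibutylboron enolate of 13 (O-dibutylboryl, aryl cis to O–B) | CCCCB(CCCC)O/C(=C\c1cc(C2OCCO2)cc(OCOC)c1F)N1[C@H](Cc2ccccc2)COC1=O | intermediate (not isolated)
16 | O-dibutylboryl aldolate of 17, (2R,3R) | COc1ccc([C@H](OB(CCCC)CCCC)[C@H](C(=O)N3[C@H](Cc4ccccc4)COC3=O)c2cc(C3OCCO3)cc(OCOC)c2F)cc1OC | intermediate (not isolated)
17 | (4R)-4-benzyl-3-[(2R,3R)-3-(3,4-dimethoxyphenyl)-2-[5-(1,3-dioxolan-2-yl)-2-fluoro-3-(methoxymethoxy)phenyl]-3-hydroxypropanoyl]-1,3-oxazolidin-2-one | COc1ccc([C@H](O)[C@H](C(=O)N3[C@H](Cc4ccccc4)COC3=O)c2cc(C3OCCO3)cc(OCOC)c2F)cc1OC | intermediate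
18 | (1R,2S)-1-(3,4-dimethoxyphenyl)-2-[5-(1,3-dioxolan-2-yl)-2-fluoro-3-(methoxymethoxy)phenyl]propane-1,3-diol | COc1ccc([C@H](O)[C@H](CO)c2cc(C3OCCO3)cc(OCOC)c2F)cc1OC | intermediate
19 | 3-[(1R,2S)-1-(3,4-dimethoxyphenyl)-1,3-dihydroxypropan-2-yl]-4-fluoro-5-(methoxymethoxy)benzaldehyde | COc1ccc([C@H](O)[C@H](CO)c2cc(C=O)cc(OCOC)c2F)cc1OC | intermediate
20 | 3-[(1R,2S)-1-(3,4-dimethoxyphenyl)-1-hydroxy-3-(triphenylmethoxy)propan-2-yl]-4-fluoro-5-(methoxymethoxy)benzaldehyde | COc1ccc([C@H](O)[C@H](COC(c3ccccc3)(c3ccccc3)c3ccccc3)c2cc(C=O)cc(OCOC)c2F)cc1OC | intermediate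
21 | sodium alkoxide of 20 (C2–O⁻ Na⁺) | [Na+].COc1ccc([C@H]([O-])[C@H](COC(c3ccccc3)(c3ccccc3)c3ccccc3)c2cc(C=O)cc(OCOC)c2F)cc1OC | intermediate (not isolated)
22 | (2R,3S)-2-(3,4-dimethoxyphenyl)-7-(methoxymethoxy)-3-[(triphenylmethoxy)methyl]-2,3-dihydro-1-benzofuran-5-carbaldehyde | COc1ccc([C@@H]2Oc3c(OCOC)cc(C=O)cc3[C@H]2COC(c4ccccc4)(c4ccccc4)c4ccccc4)cc1OC | intermediate
23 | malonic acid | OC(=O)CC(=O)O | starting material
24 | 2-{[(2R,3S)-2-(3,4-dimethoxyphenyl)-7-(methoxymethoxy)-3-[(triphenylmethoxy)methyl]-2,3-dihydro-1-benzofuran-5-yl]methylidene}propanedioic acid | COc1ccc([C@@H]2Oc3c(OCOC)cc(C=C(C(=O)O)C(=O)O)cc3[C@H]2COC(c4ccccc4)(c4ccccc4)c4ccccc4)cc1OC | intermediate (not isolated)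
25 | (2E)-3-{(2R,3S)-2-(3,4-dimethoxyphenyl)-7-(methoxymethoxy)-3-[(triphenylmethoxy)methyl]-2,3-dihydro-1-benzofuran-5-yl}prop-2-enoic acid | COc1ccc([C@@H]2Oc3c(OCOC)cc(/C=C/C(=O)O)cc3[C@H]2COC(c4ccccc4)(c4ccccc4)c4ccccc4)cc1OC | intermediate
26 | (2E)-3-[(2R,3S)-2-(3,4-dimethoxyphenyl)-7-hydroxy-3-(hydroxymethyl)-2,3-dihydro-1-benzofuran-5-yl]prop-2-enoic acid | COc1ccc([C@@H]2Oc3c(O)cc(/C=C/C(=O)O)cc3[C@H]2CO)cc1OC | target

**Step count and risks**

Total step count: 13. Longest linear sequence: 13 steps (1 → 26).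

Steps most likely to fail: 11, 13 and 2.

Step 11 (ring closure). The alkoxide may add to the formyl group and the hemiacetal alkoxide may then transfer hydride to a second aldehyde (Tishchenko- or Cannizzaro-type redox). Closure may also be slowed by electron release from the ortho MOM ether, so that material is consumed before fluoride is expelled. The fallback exchanges the activating group for one that is inert to alkoxides. It sets out from 20: iodine in aqueous ammonia/THF at room temperature should convert the formyl group into a nitrile, giving 3-[(1R,2S)-1-(3,4-dimethoxyphenyl)-1-hydroxy-3-(triphenylmethoxy)propan-2-yl]-4-fluoro-5-(methoxymethoxy)benzonitrile F1. NaH in THF should then close the ring by the same addition–elimination to (2R,3S)-2-(3,4-dimethoxyphenyl)-7-(methoxymethoxy)-3-[(triphenylmethoxy)methyl]-2,3-dihydro-1-benzofuran-5-carbonitrile F2. DIBAL-H in toluene at −78 °C, followed by hydrolytic work-up of the aldimine, comes back to the route at 22.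

Step 13 (final deprotection). Acid may ionise the benzylic C2–O1 bond, which is stabilised by the dimethoxyphenyl ring, leading to epimerisation at C2 or ring opening before the phenolic MOM group is fully lost. The fallback moves the deprotection one step earlier, where no carboxylic acid is present and methanol can serve as acetal acceptor under milder acid, and ends with the C=C bond formation. It sets out from 22: 0.5 M HCl in MeOH/THF at room temperature with aqueous work-up should give (2R,3S)-2-(3,4-dimethoxyphenyl)-7-hydroxy-3-(hydroxymethyl)-2,3-dihydro-1-benzofuran-5-carbaldehyde F3. Doebner–Knoevenagel condensation of this aldehyde with malonic acid 23 (pyridine, piperidine cat., 90 °C) would pass through 2-{[(2R,3S)-2-(3,4-dimethoxyphenyl)-7-hydroxy-3-(hydroxymethyl)-2,3-dihydro-1-benzofuran-5-yl]methylidene}propanedioic acid F4 and decarboxylate, coming back to the route at 26.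

Step 2 (phenol installation). The ortho-fluoroaryllithium may lose lithium fluoride to form an aryne, or exchange bromine with unreacted 2 (halogen dance) before it is trapped, which would scramble the substitution pattern. The fallback replaces deprotonation by sterically governed C–H borylation. It sets out from 2: [Ir(OMe)(cod)]2, 4,4'-di-tert-butyl-2,2'-bipyridine and B2pin2 in THF at 70 °C should borylate the only C–H bond not flanked by a large substituent (ortho to fluorine), giving 2-[3-bromo-5-(1,3-dioxolan-2-yl)-2-fluorophenyl]-4,4,5,5-tetramethyl-1,3,2-dioxaborolane F5. Oxidation with sodium perborate in THF/water comes back to the route at 5.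

**Further compounds**

F1 | step 11 | 3-[(1R,2S)-1-(3,4-dimethoxyphenyl)-1-hydroxy-3-(triphenylmethoxy)propan-2-yl]-4-fluoro-5-(methoxymethoxy)benzonitrile | COc1ccc([C@H](O)[C@H](COC(c3ccccc3)(c3ccccc3)c3ccccc3)c2cc(C#N)cc(OCOC)c2F)cc1OC
F2 | step 11 | (2R,3S)-2-(3,4-dimethoxyphenyl)-7-(methoxymethoxy)-3-[(triphenylmethoxy)methyl]-2,3-dihydro-1-benzofuran-5-carbonitrile | COc1ccc([C@@H]2Oc3c(OCOC)cc(C#N)cc3[C@H]2COC(c4ccccc4)(c4ccccc4)c4ccccc4)cc1OC
F3 | step 13 | (2R,3S)-2-(3,4-dimethoxyphenyl)-7-hydroxy-3-(hydroxymethyl)-2,3-dihydro-1-benzofuran-5-carbaldehyde | COc1ccc([C@@H]2Oc3c(O)cc(C=O)cc3[C@H]2CO)cc1OC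
F4 | step 13 | 2-{[(2R,3S)-2-(3,4-dimethoxyphenyl)-7-hydroxy-3-(hydroxymethyl)-2,3-dihydro-1-benzofuran-5-yl]methylidene}propanedioic acid | COc1ccc([C@@H]2Oc3c(O)cc(C=C(C(=O)O)C(=O)O)cc3[C@H]2CO)cc1OC
F5 | step 2 | 2-[3-bromo-5-(1,3-dioxolan-2-yl)-2-fluorophenyl]-4,4,5,5-tetramethyl-1,3,2-dioxaborolane | CC1(C)OB(OC1(C)C)c1cc(C2OCCO2)cc(Br)c1F
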